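**Retrosynthetic overview**

1. The strategy rests on the E C20=C21 bond of the C18=C19(Me)–C20=C21 diene inside the 16-membered lactone ring (C1–C8, C17–C23, O), which sits between allylic C20 and the C22 methine. It is written as a sulfone bridging C20 and C21 in a 17-membered ring and is made last by Ramberg–Bäcklund contraction with loss of SO2.
2. The 17-membered ring is closed by attack of a C21 thiolate on a C20 allylic bromide within a seco ester whose C1–O23 ester bond is made intermolecularly beforehand.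
3. C1–C20 acid: C5–C6 Suzuki coupling of (2E,4Z)-5-iodohexa-2,4-dienoic acid with a C6 alkenylboronate on the cis-decalin. Rings A and B form together (bonds C9–C14 and C8–C17) by intramolecular Diels–Alder reaction of a Z-enal/E,E,E-triene built from a (4R,6S)-dioxane building block that carries C11 and C13.
4. C21–C27 thioacetate: two tartrate crotylborations starting from D-alaninol (C26), then N-acetylation and thio-Mitsunobu reaction at C21.
5. Ring order: A and B (step 14), 17-membered thia-lactone (step 32), 16-membered lactone by contraction (step 34); C13 carbamate and desilylation follow.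

Key step: step 34

Remark: atoms carry superstolide numbering (C1 lactone carbonyl, C23 lactone carbinol, C27 the methyl on C26); the two tartrate (E)-crotylboronates are assumed to be available as stock solutions prepared from trans-2-butene.

**Route**

Step 1
Reactants: 1 tert-butyl 2-[(4R,6S)-6-(hydroxymethyl)-2,2-dimethyl-1,3-dioxan-4-yl]acetate
Product: 2 tert-butyl 2-[(4R,6S)-6-formyl-2,2-dimethyl-1,3-dioxan-4-yl]acetate (C14 aldehyde)
Conditions: TEMPO (cat.), KBr (cat.), NaOCl, NaHCO3, CH2Cl2/H2O, 0 °C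
Reagents that add atoms: none
Why: Anelli-type TEMPO/hypochlorite oxidation of a primary alcohol stops at the aldehyde under buffered biphasic conditions and should leave the acetonide, the tert-butyl ester and the α-oxygenated stereocentre untouched.

Step 2
Reactants: 2 C14 aldehyde
Product: 3 tert-butyl 2-[(4R,6S)-2,2-dimethyl-6-[(E)-3-oxoprop-1-enyl]-1,3-dioxan-4-yl]acetate (C16 enal)
Conditions: Ph3P=CHCHO, toluene, 60 °C
Reagents that add atoms: (triphenylphosphoranylidene)acetaldehyde, O=CC=P(c1ccccc1)(c1ccccc1)c1ccccc1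
Why: Wittig reaction of the stabilised formylmethylene ylide should give the E C14=C15 alkene, the α-alkoxy aldehyde being more electrophilic than the enal product so that a second homologation is held back.

Step 3
Reactants: 4 ethyl tiglate
Product: 5 ethyl (E)-4-bromo-2-methylbut-2-enoate
Conditions: NBS, AIBN (cat.), PhCF3, reflux
Reagents that add atoms: N-bromosuccinimide, BrN1C(=O)CCC1=O
Why: Wohl–Ziegler bromination should take place at the γ-methyl group through the delocalised allylic radical, leaving the E trisubstituted alkene in place.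

Step 4
Reactants: 5 ethyl (E)-4-bromo-2-methylbut-2-enoate
Product: 6 ethyl (E)-4-(diethoxyphosphoryl)-2-methylbut-2-enoate
Conditions: P(OEt)3, neat, 120 °C
Reagents that add atoms: triethyl phosphite, CCOP(OCC)OCC
Why: Michaelis–Arbuzov reaction of a primary allylic bromide with a trialkyl phosphite is reliable and keeps the alkene geometry.

Step 5
Reactants: 3 C16 enal; 6 ethyl (E)-4-(diethoxyphosphoryl)-2-methylbut-2-enoate
Product: 7 acetonide-protected ethyl E,E,E-trienoate of the C9–C20 chain (C9 tert-butyl ester)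
Conditions: LiN(SiMe3)2, THF, −78 °C to 0 °C
Reagents that add atoms: none
Why: Vinylogous Horner–Wadsworth–Emmons olefination through the α-carbon of the lithiated allylic phosphonate should form C16=C17 as the E isomer and so complete the C14–C19 triene with the C19 methyl and the C20 ester in place.

Step 6
Reactants: 7 acetonide trienoate
Product: 8 ethyl (2E,4E,6E)-7-[(2S,4R)-4-hydroxy-6-oxooxan-2-yl]-2-methylhepta-2,4,6-trienoate (δ-lactone C9/O13; 11-OH free)
Conditions: CF3CO2H/CH2Cl2 (1:4), H2O (2 equiv), 0 °C to rt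
Reagents that add atoms: none
Why: Acid should cleave the acetonide and the tert-butyl ester, and the liberated 3,5-dihydroxy acid lactonises through O13 to the six-membered ring, which differentiates O13 (acylated) from O11 (free); conjugation of the triene with the C20 ester disfavours ionisation at allylic C13.

Step 7
Reactants: 8 hydroxy lactone
Product: 9 ethyl (2E,4E,6E)-7-[(2S,4R)-4-methoxy-6-oxooxan-2-yl]-2-methylhepta-2,4,6-trienoate
Conditions: Me3OBF4, 1,8-bis(dimethylamino)naphthalene, CH2Cl2, rt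
Reagents that add atoms: trimethyloxonium tetrafluoroborate, C[O+](C)C.F[B-](F)(F)F
Why: Meerwein-salt O-methylation with a hindered non-nucleophilic base should methylate the only free hydroxyl (O11) without the β-elimination that alkoxide conditions would cause in a β-hydroxy lactone.

Step 8
Reactants: 9 methoxy lactone
Product: 10 C9 Weinreb amide of the C9–C20 chain (11-OMe; 13-OH free; C20 ethyl ester)
Conditions: MeNH(OMe)·HCl, AlMe3, CH2Cl2, −20 °C to 0 °C
Reagents that add atoms: N,O-dimethylhydroxylamine hydrochloride, CNOC.Cl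
Why: Weinreb aminolysis with the aluminium amide should open the reactive δ-lactone faster than it attacks the conjugated and deactivated ethyl trienoate, which releases the C13 hydroxyl.

Step 9
Reactants: 10 Weinreb amide alcohol
Product: 11 13-O-triethylsilyl Weinreb amide
Conditions: Et3SiCl, imidazole, CH2Cl2, 0 °C
Reagents that add atoms: chlorotriethylsilane, CC[Si](Cl)(CC)CC
Why: Standard silylation of a secondary allylic alcohol installs the C13 protecting group that is carried to the end of the route.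

Step 10
Reactants: 11 13-O-triethylsilyl Weinreb amide
Product: 12 C9 aldehyde with free C20 allylic alcohol
Conditions: i-Bu2AlH (4 equiv), CH2Cl2, −78 °C; aq. KNaC4H4O6
Reagents that add atoms: none
Why: Hydride reduction with i-Bu2AlH should stop at the chelated tetrahedral stage of the Weinreb amide (aldehyde on work-up) while the conjugated ethyl ester is reduced fully to the C20 allylic alcohol.

Step 11
Reactants: 12 C9 aldehyde
Product: 13 methyl Z-enoate of the C7–C20 chain (13-OTES; 20-OH free)
Conditions: (CF3CH2O)2P(O)CH(CH3)CO2CH3, KN(SiMe3)2, 18-crown-6, THF, −78 °C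
Reagents that add atoms: methyl 2-[bis(2,2,2-trifluoroethoxy)phosphoryl]propanoate, COC(=O)C(C)P(=O)(OCC(F)(F)F)OCC(F)(F)F
Why: Still–Gennari olefination with the bis(trifluoroethyl) phosphonate under dissociating conditions should give the kinetic Z trisubstituted enoate (C7 cis to C10), which is the dienophile geometry the decalin requires.

Step 12
Reactants: 13 Z-enoate alcohol
Product: 14 bis(triethylsilyl) ether of the Z-enoate (13-OTES and 20-OTES)
Conditions: Et3SiCl, imidazole, CH2Cl2, 0 °C
Reagents that add atoms: chlorotriethylsilane, CC[Si](Cl)(CC)CC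
Why: Silylation of the primary allylic alcohol gives a C20 ether that can later be removed in the presence of the secondary C13 triethylsilyl and C25 tert-butyldimethylsilyl ethers.

Step 13
Reactants: 14 bis-silylated Z-enoate
Product: 15 Z allylic alcohol (C7-OH)
Conditions: i-Bu2AlH (2.5 equiv), CH2Cl2, −78 °C
Reagents that add atoms: none
Why: 1,2-Reduction of the enoate with i-Bu2AlH at low temperature should give the allylic alcohol without Z/E isomerisation or loss of the silyl ethers.

Step 14
Reactants: 15 Z allylic alcohol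
Product: 17 cis-decalin aldehyde (C7 aldehyde on C8; 13-OTES; C17 side chain C18=C19(Me)–C20H2OTES), via Z-enal 16 (not isolated)
Conditions: MnO2, CH2Cl2, rt; filtration; then toluene, BHT (cat.), 60 °C
Reagents that add atoms: none
Why: Allylic oxidation gives the Z enal, which should undergo an intramolecular Diels–Alder reaction of the C8=C9 dienophile with the C14–C17 diene through the endo-aldehyde transition state that a Z dienophile needs for cis ring fusion, the E,E diene placing C13 and C18 cis and a chair-like tether with the C11 methoxy and C13 silyloxy groups equatorial choosing the diene face, so that C8, C9, C14 and C17 are set together.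

Step 15
Reactants: 17 cis-decalin aldehyde
Product: 18 E alkenyl pinacolboronate at C6 (C7=C6–Bpin on C8)
Conditions: Cl2CHB(pin), CrCl2, LiI, THF, rt
Reagents that add atoms: 2-(dichloromethyl)-4,4,5,5-tetramethyl-1,3,2-dioxaborolane, ClC(Cl)B1OC(C)(C)C(C)(C)O1
Why: Takai–Utimoto borylolefination with the geminal dichromium reagent should convert the non-enolisable α-quaternary aldehyde into the E alkenylboronate under neutral conditions.

Step 16
Reactants: 19 but-2-yn-1-ol
Product: 21 (Z)-3-iodobut-2-en-1-ol, via vinylalanate 20 (not isolated)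
Conditions: NaAlH2(OCH2CH2OCH3)2, THF, 0 °C to rt; then I2, −78 °C to 0 °C
Reagents that add atoms: iodine, II
Why: Hydroxyl-directed trans-hydroalumination of the propargylic alcohol places aluminium at C3 in a cyclic alanate, and iodinolysis with retention should give the Z vinyl iodide (iodine cis to the carbinol carbon).

Step 17
Reactants: 21 (Z)-3-iodobut-2-en-1-ol
Product: 23 methyl (2E,4Z)-5-iodohexa-2,4-dienoate, via (Z)-3-iodobut-2-enal 22 (not isolated)
Conditions: MnO2, Ph3P=CHCO2CH3, CH2Cl2, rt
Reagents that add atoms: methyl (triphenylphosphoranylidene)acetate, COC(=O)C=P(c1ccccc1)(c1ccccc1)c1ccccc1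
Why: Tandem MnO2 oxidation–Wittig olefination traps the volatile and isomerisation-prone Z iodo enal as it forms, and the stabilised ylide should give the 2E alkene.

Step 18
Reactants: 23 methyl (2E,4Z)-5-iodohexa-2,4-dienoate
Product: 24 (2E,4Z)-5-iodohexa-2,4-dienoic acid
Conditions: LiOH, THF/H2O, 0 °C to rt; then 1 M HCl
Reagents that add atoms: lithium hydroxide, [Li+].[OH-]
Why: Saponification of the methyl ester should proceed without touching the vinyl iodide or the alkene geometries.

Step 19
Reactants: 18 alkenyl pinacolboronate; 24 (2E,4Z)-5-iodohexa-2,4-dienoic acid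
Product: 25 (2E,4Z,6E)-trienoic acid of the decalin (C1 acid; 13-OTES; 20-OTES)
Conditions: Pd(PPh3)4 (10 mol %), TlOEt, THF/H2O (3:1), rt, dark
Reagents that add atoms: none
Why: Suzuki–Miyaura coupling with thallium-base acceleration should join C5 and C6 at room temperature with retention of both alkene geometries, the iodo acid reacting as its carboxylate.

Step 20
Reactants: 26 D-alaninol
Product: 27 (R)-2-(dibenzylamino)propan-1-ol
Conditions: BnBr (2.2 equiv), K2CO3, CH3CN, reflux
Reagents that add atoms: benzyl bromide, BrCc1ccccc1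
Why: Double N-alkylation of the primary amine gives the dibenzylamine, which both blocks the nitrogen and later enforces non-chelation control.

Step 21
Reactants: 27 (R)-2-(dibenzylamino)propan-1-ol
Product: 28 (R)-2-(dibenzylamino)propanal
Conditions: (COCl)2, DMSO, CH2Cl2, −78 °C; then Et3N
Reagents that add atoms: none
Why: Swern oxidation should give the N,N-dibenzyl α-amino aldehyde without racemisation when it is used crude, the bulky amino group suppressing enolisation.

Step 22
Reactants: 28 (R)-2-(dibenzylamino)propanal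
Product: 29 (2R,3S,4S)-2-(dibenzylamino)-4-methylhex-5-en-3-ol (C24–C27 with vinyl as future C23)
Conditions: diisopropyl (R,R)-tartrate (E)-crotylboronate, 4 Å MS, toluene, −78 °C; then aq. NaOH
Reagents that add atoms: diisopropyl (4R,5R)-2-[(E)-but-2-enyl]-1,3,2-dioxaborolane-4,5-dicarboxylate, C/C=C/CB1O[C@@H](C(=O)OC(C)C)[C@H](C(=O)OC(C)C)O1
Why: Roush crotylboration through a closed chair transition state should give the C24/C25 anti relationship from the E reagent, the (R,R)-tartrate directing attack to the si face (25S), which coincides with the Felkin–Anh non-chelation preference of the dibenzylamino aldehyde (C25/C26 anti), a matched pairing.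

Step 23
Reactants: 29 homoallylic alcohol
Product: 30 25-O-tert-butyldimethylsilyl ether of 29
Conditions: t-BuMe2SiOTf, 2,6-lutidine, CH2Cl2, −78 °C to 0 °C
Reagents that add atoms: tert-butyldimethylsilyl triflate, CC(C)(C)[Si](C)(C)OS(=O)(=O)C(F)(F)F
Why: Silyl triflate with a hindered base should silylate the hindered secondary C25 hydroxyl cleanly, giving the protecting group that lasts to the final step.

Step 24
Reactants: 30 silyl ether
Product: 31 C23 aldehyde (α-methyl at C24; 25-OTBS; 26-NBn2)
Conditions: K2OsO4·2H2O (cat.), NaIO4, 2,6-lutidine, dioxane/H2O (3:1), rt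
Reagents that add atoms: sodium periodate (oxygen relayed through the osmate ester), [Na+].[O-]I(=O)(=O)=O
Why: Lemieux–Johnson cleavage of the terminal alkene buffered with 2,6-lutidine should give the α-methyl aldehyde without epimerisation at C24 and without oxidising the protected amine.

Step 25
Reactants: 31 C23 aldehyde
Product: 32 homoallylic alcohol C21'–C27 (23-OH free; 25-OTBS; terminal vinyl as future C21)
Conditions: diisopropyl (S,S)-tartrate (E)-crotylboronate, 4 Å MS, toluene, −78 °C; then aq. NaOH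
Reagents that add atoms: diisopropyl (4S,5S)-2-[(E)-but-2-enyl]-1,3,2-dioxaborolane-4,5-dicarboxylate, C/C=C/CB1O[C@H](C(=O)OC(C)C)[C@@H](C(=O)OC(C)C)O1
Why: The second Roush crotylboration should give C22/C23 anti from the E reagent, the (S,S)-tartrate attacking the re face (23R) in the Felkin sense of the α-methyl aldehyde (C23/C24 syn), again a matched pairing that leaves the C23 hydroxyl free beside the C25 silyl ether.

Step 26
Reactants: 32 homoallylic alcohol
Product: 34 C21/C23 diol (21-OH primary; 23-OH; 25-OTBS; 26-NBn2), via aldehyde 33 (not isolated)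
Conditions: K2OsO4·2H2O (cat.), NaIO4, 2,6-lutidine, dioxane/H2O, rt; extractive work-up; then NaBH4, MeOH, 0 °C
Reagents that add atoms: sodium periodate (oxygen relayed through the osmate ester), [Na+].[O-]I(=O)(=O)=O
Why: Lemieux–Johnson cleavage removes the extra vinyl carbon and immediate borohydride reduction of the crude β-hydroxy aldehyde should give the C21 primary alcohol before retro-aldol or epimerisation at C22 can occur.

Step 27
Reactants: 34 dibenzylamino diol
Product: 36 acetamido diol (26-NHAc; 21-OH; 23-OH; 25-OTBS), via primary amine 35 (not isolated)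
Conditions: H2 (1 atm), Pd(OH)2/C, MeOH, rt; filtration; then Ac2O, rt
Reagents that add atoms: acetic anhydride, CC(=O)OC(C)=O
Why: Hydrogenolysis removes both N-benzyl groups at a stage that holds no alkene or sulfur, and acetic anhydride in methanol should acylate the amine chemoselectively over the hydroxyls.

Step 28
Reactants: 36 acetamido diol
Product: 37 C21 thioacetate with free 23-OH (C21–C27 fragment)
Conditions: PPh3, i-PrO2CN=NCO2i-Pr, CH3COSH, THF, 0 °C to rt
Reagents that add atoms: thioacetic acid, CC(=O)S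
Why: Mitsunobu thioesterification should be selective for the primary C21 hydroxyl over the secondary C23 hydroxyl, which is flanked by two methyl-bearing carbons.

Step 29
Reactants: 25 trienoic acid; 37 thioacetate alcohol
Product: 39 seco ester (C1–O23 ester; 20-OTES; C21 thioacetate), via mixed anhydride 38 (not isolated)
Conditions: 2,4,6-Cl3C6H2COCl, Et3N, THF, rt; then 37, DMAP, toluene, rt
Reagents that add atoms: none
Why: Yamaguchi esterification through the trichlorobenzoyl mixed anhydride and the acylpyridinium should acylate the hindered C23 hydroxyl intermolecularly at room temperature, conditions under which the thioacetate and the silyl ethers persist.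

Step 30
Reactants: 39 seco ester
Product: 40 C20 allylic alcohol of the seco ester
Conditions: PPTS (cat.), MeOH/CH2Cl2 (1:1), 0 °C
Reagents that add atoms: none
Why: Mild acid methanolysis should remove the primary allylic triethylsilyl ether much faster than the hindered secondary C13 triethylsilyl and C25 tert-butyldimethylsilyl ethers.

Step 31
Reactants: 40 C20 allylic alcohol
Product: 41 C20 allylic bromide of the seco ester
Conditions: CBr4, PPh3, CH2Cl2, −20 °C to 0 °C
Reagents that add atoms: carbon tetrabromide, BrC(Br)(Br)Br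
Why: Appel bromination of a primary allylic alcohol proceeds by direct displacement under neutral conditions and should tolerate the thioacetate, the ester and the silyl ethers.

Step 32
Reactants: 41 bromo thioacetate seco ester
Product: 43 17-membered thia-lactone (sulfide bridging C20 and C21), via thiol 42 (not isolated)
Conditions: K2CO3, degassed MeOH/THF (1:1), rt, 0.5 mM, slow addition of 41
Reagents that add atoms: none
Why: Methanolysis of the thioacetate releases the thiolate, whose soft SN2 attack on the primary allylic bromide (macrocyclic thioetherification at high dilution) should outrun methanolysis of the bromide and attack on the hindered conjugated ester.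

Step 33
Reactants: 43 macrocyclic sulfide
Product: 45 17-membered macrocyclic sulfone bridging C20 and C21, via sulfoxide 44 (not isolated)
Conditions: H2O2 (30% aq.), (NH4)6Mo7O24·4H2O (cat.), EtOH, 0 °C to rt
Reagents that add atoms: hydrogen peroxide, OO
Why: Molybdate-catalysed peroxide oxidation is selective for sulfur over the alkenes and should carry the allylic sulfoxide on to the sulfone quickly enough to prevent loss through sulfoxide–sulfenate rearrangement.

Step 34
Reactants: 45 17-membered macrocyclic sulfone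
Product: 48 bis-silylated descarbamoyl superstolide A (13-OTES; 25-OTBS), via bromo sulfone 46 (not isolated), via episulfone 47 (not isolated)
Conditions: CBr2F2, KOH on Al2O3, t-BuOH/CH2Cl2, 0 °C to rt
Reagents that add atoms: none
Why: Ramberg–Bäcklund reaction in its one-flask halogenative form: supported hydroxide removes the more acidic allylic α-sulfonyl proton at C20, the carbanion takes bromine from CBr2F2 to give bromo sulfone 46, and deprotonation at C21 is followed by intramolecular displacement of bromide (3-exo-tet) to the thiirane 1,1-dioxide 47. Cheletropic loss of SO2 from 47 then joins C20 and C21 as a double bond, so that the 17-membered sulfone ring contracts to the 16-membered lactone ring; contraction of macrocyclic and allylic sulfones to cycloalkenes and 1,3-dienes under these conditions is the closest known reaction type. No stereocentre is formed, and the only new stereo-element is the C20=C21 geometry. The E geometry should be secured by base-mediated equilibration of the episulfone to its trans isomer and by the strain that a Z alkene next to E-C18=C19 would cause inside the ring. C22 is β to sulfur and keeps its configuration, and halogenation at either α-carbon leads to the same episulfone. The low-water supported base at 0 °C is chosen to spare the hindered C23 ester, the acetamide and both silyl ethers.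

Step 35
Reactants: 48 bis-silylated macrolide
Product: 49 C13 alcohol (25-OTBS retained)
Conditions: PPTS, MeOH/CH2Cl2, rt
Reagents that add atoms: none
Why: Acid-catalysed methanolysis should remove the secondary triethylsilyl ether selectively, the secondary tert-butyldimethylsilyl ether at the hindered C25 position being far more stable.

Step 36
Reactants: 49 C13 alcohol
Product: 51 25-O-tert-butyldimethylsilyl superstolide A (C13 carbamate), via N-trichloroacetyl carbamate 50 (not isolated)
Conditions: Cl3CC(O)NCO, CH2Cl2, 0 °C; then K2CO3, MeOH, 0 °C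
Reagents that add atoms: trichloroacetyl isocyanate, O=C=NC(=O)C(Cl)(Cl)Cl
Why: Kočovský carbamoylation: the acyl isocyanate adds to the only free hydroxyl and brief methanolysis removes the trichloroacetyl group to leave the primary carbamate, conditions the hindered lactone should survive.

Step 37
Reactants: 51 25-O-silyl superstolide A
Product: 52 superstolide A
Conditions: HF·pyridine, pyridine, THF, 0 °C to rt
Reagents that add atoms: none
Why: Buffered fluoride desilylation should remove the last silyl ether at C25 without affecting the carbamate, the lactone or the polyene.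

**Compound list**

1 | tert-butyl 2-[(4R,6S)-6-(hydroxymethyl)-2,2-dimethyl-1,3-dioxan-4-yl]acetate | CC(C)(C)OC(=O)C[C@H]1C[C@@H](CO)OC(C)(C)O1 | starting material
2 | tert-butyl 2-[(4R,6S)-6-formyl-2,2-dimethyl-1,3-dioxan-4-yl]acetate | CC(C)(C)OC(=O)C[C@H]1C[C@@H](C=O)OC(C)(C)O1 | intermediate
3 | tert-butyl 2-[(4R,6S)-2,2-dimethyl-6-[(E)-3-oxoprop-1-enyl]-1,3-dioxan-4-yl]acetate | CC(C)(C)OC(=O)C[C@H]1C[C@@H](/C=C/C=O)OC(C)(C)O1 | intermediate
4 | ethyl tiglate | C/C=C(\C)C(=O)OCC | starting material
5 | ethyl (E)-4-bromo-2-methylbut-2-enoate | BrC/C=C(\C)C(=O)OCC | intermediate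
6 | ethyl (E)-4-(diethoxyphosphoryl)-2-methylbut-2-enoate | CCOC(=O)/C(C)=C/CP(=O)(OCC)OCC | intermediate
7 | acetonide-protected ethyl E,E,E-trienoate, C9–C20 (C9 tert-butyl ester) | CC(C)(C)OC(=O)C[C@H]1C[C@@H](/C=C/C=C/C=C(\C)C(=O)OCC)OC(C)(C)O1 | intermediate
8 | ethyl (2E,4E,6E)-7-[(2S,4R)-4-hydroxy-6-oxooxan-2-yl]-2-methylhepta-2,4,6-trienoate | O=C1C[C@H](O)C[C@@H](/C=C/C=C/C=C(\C)C(=O)OCC)O1 | intermediate
9 | ethyl (2E,4E,6E)-7-[(2S,4R)-4-methoxy-6-oxooxan-2-yl]-2-methylhepta-2,4,6-trienoate | O=C1C[C@H](OC)C[C@@H](/C=C/C=C/C=C(\C)C(=O)OCC)O1 | intermediate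
10 | C9 Weinreb amide, 11-OMe, 13-OH, C20 ethyl ester | CON(C)C(=O)C[C@H](OC)C[C@H](O)/C=C/C=C/C=C(\C)C(=O)OCC | intermediate
11 | 13-O-triethylsilyl ether of 10 | CON(C)C(=O)C[C@H](OC)C[C@H](O[Si](CC)(CC)CC)/C=C/C=C/C=C(\C)C(=O)OCC | intermediate
12 | C9 aldehyde, 13-OTES, 20-OH | O=CC[C@H](OC)C[C@H](O[Si](CC)(CC)CC)/C=C/C=C/C=C(\C)CO | intermediate
13 | methyl Z-enoate C7–C20, 13-OTES, 20-OH | COC(=O)/C(C)=C\C[C@H](OC)C[C@H](O[Si](CC)(CC)CC)/C=C/C=C/C=C(\C)CO | intermediate
14 | methyl Z-enoate, 13-OTES, 20-OTES | COC(=O)/C(C)=C\C[C@H](OC)C[C@H](O[Si](CC)(CC)CC)/C=C/C=C/C=C(\C)CO[Si](CC)(CC)CC | intermediate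
15 | Z allylic alcohol (C7-OH), 13-OTES, 20-OTES | OC/C(C)=C\C[C@H](OC)C[C@H](O[Si](CC)(CC)CC)/C=C/C=C/C=C(\C)CO[Si](CC)(CC)CC | intermediate
16 | Z enal (Diels–Alder substrate) | O=C/C(C)=C\C[C@H](OC)C[C@H](O[Si](CC)(CC)CC)/C=C/C=C/C=C(\C)CO[Si](CC)(CC)CC | intermediate
17 | cis-decalin C7 aldehyde, 13-OTES, 20-OTES | CO[C@@H]1C[C@H](O[Si](CC)(CC)CC)[C@@H]2C=C[C@H](/C=C(\C)CO[Si](CC)(CC)CC)[C@](C)(C=O)[C@@H]2C1 | intermediate
18 | decalin E alkenyl pinacolboronate (C6) | CO[C@@H]1C[C@H](O[Si](CC)(CC)CC)[C@@H]2C=C[C@H](/C=C(\C)CO[Si](CC)(CC)CC)[C@](C)(/C=C/B3OC(C)(C)C(C)(C)O3)[C@@H]2C1 | intermediate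
19 | but-2-yn-1-ol | CC#CCO | starting material
20 | cyclic sodium vinylalanate from 19 | CC1=CCO[Al-]1(OCCOC)OCCOC.[Na+] | intermediate
21 | (Z)-3-iodobut-2-en-1-ol | C/C(I)=C/CO | intermediate
22 | (Z)-3-iodobut-2-enal | C/C(I)=C/C=O | intermediate
23 | methyl (2E,4Z)-5-iodohexa-2,4-dienoate | COC(=O)/C=C/C=C(/C)I | intermediate
24 | (2E,4Z)-5-iodohexa-2,4-dienoic acid | OC(=O)/C=C/C=C(/C)I | intermediate
25 | decalin (2E,4Z,6E)-trienoic acid, C1–C20, 13-OTES, 20-OTES | CO[C@@H]1C[C@H](O[Si](CC)(CC)CC)[C@@H]2C=C[C@H](/C=C(\C)CO[Si](CC)(CC)CC)[C@](C)(/C=C/C(C)=C\C=C\C(=O)O)[C@@H]2C1 | intermediate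
26 | D-alaninol, (R)-2-aminopropan-1-ol | C[C@@H](N)CO | starting material
27 | (R)-2-(dibenzylamino)propan-1-ol | C[C@@H](N(Cc1ccccc1)Cc1ccccc1)CO | intermediate
28 | (R)-2-(dibenzylamino)propanal | C[C@@H](N(Cc1ccccc1)Cc1ccccc1)C=O | intermediate
29 | (2R,3S,4S)-2-(dibenzylamino)-4-methylhex-5-en-3-ol | C=C[C@H](C)[C@H](O)[C@@H](C)N(Cc1ccccc1)Cc1ccccc1 | intermediate
30 | 25-O-TBS ether of 29 | C=C[C@H](C)[C@H](O[Si](C)(C)C(C)(C)C)[C@@H](C)N(Cc1ccccc1)Cc1ccccc1 | intermediate
31 | C23 aldehyde, 25-OTBS, 26-NBn2 | O=C[C@H](C)[C@H](O[Si](C)(C)C(C)(C)C)[C@@H](C)N(Cc1ccccc1)Cc1ccccc1 | intermediate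
32 | second homoallylic alcohol, 23-OH, 25-OTBS, 26-NBn2 | C=C[C@@H](C)[C@@H](O)[C@H](C)[C@H](O[Si](C)(C)C(C)(C)C)[C@@H](C)N(Cc1ccccc1)Cc1ccccc1 | intermediate
33 | C21 aldehyde, 23-OH, 25-OTBS, 26-NBn2 | O=C[C@@H](C)[C@@H](O)[C@H](C)[C@H](O[Si](C)(C)C(C)(C)C)[C@@H](C)N(Cc1ccccc1)Cc1ccccc1 | intermediate
34 | C21/C23 diol, 25-OTBS, 26-NBn2 | OC[C@@H](C)[C@@H](O)[C@H](C)[C@H](O[Si](C)(C)C(C)(C)C)[C@@H](C)N(Cc1ccccc1)Cc1ccccc1 | intermediate
35 | primary amine diol, 25-OTBS | OC[C@@H](C)[C@@H](O)[C@H](C)[C@H](O[Si](C)(C)C(C)(C)C)[C@@H](C)N | intermediate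
36 | acetamido diol, 25-OTBS | OC[C@@H](C)[C@@H](O)[C@H](C)[C@H](O[Si](C)(C)C(C)(C)C)[C@@H](C)NC(C)=O | intermediate
37 | C21 thioacetate, 23-OH, 25-OTBS, 26-NHAc (C21–C27 fragment) | CC(=O)SC[C@@H](C)[C@@H](O)[C@H](C)[C@H](O[Si](C)(C)C(C)(C)C)[C@@H](C)NC(C)=O | intermediate
38 | mixed anhydride of 25 with 2,4,6-trichlorobenzoic acid | CO[C@@H]1C[C@H](O[Si](CC)(CC)CC)[C@@H]2C=C[C@H](/C=C(\C)CO[Si](CC)(CC)CC)[C@](C)(/C=C/C(C)=C\C=C\C(=O)OC(=O)c3c(Cl)cc(Cl)cc3Cl)[C@@H]2C1 | intermediate
39 | seco ester, 20-OTES, C21 thioacetate | CO[C@@H]1C[C@H](O[Si](CC)(CC)CC)[C@@H]2C=C[C@H](/C=C(\C)CO[Si](CC)(CC)CC)[C@](C)(/C=C/C(C)=C\C=C\C(=O)O[C@H]([C@H](C)CSC(C)=O)[C@H](C)[C@H](O[Si](C)(C)C(C)(C)C)[C@@H](C)NC(C)=O)[C@@H]2C1 | intermediate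
40 | seco ester, 20-OH, C21 thioacetate | CO[C@@H]1C[C@H](O[Si](CC)(CC)CC)[C@@H]2C=C[C@H](/C=C(\C)CO)[C@](C)(/C=C/C(C)=C\C=C\C(=O)O[C@H]([C@H](C)CSC(C)=O)[C@H](C)[C@H](O[Si](C)(C)C(C)(C)C)[C@@H](C)NC(C)=O)[C@@H]2C1 | intermediate
41 | seco ester, C20 allylic bromide, C21 thioacetate | CO[C@@H]1C[C@H](O[Si](CC)(CC)CC)[C@@H]2C=C[C@H](/C=C(\C)CBr)[C@](C)(/C=C/C(C)=C\C=C\C(=O)O[C@H]([C@H](C)CSC(C)=O)[C@H](C)[C@H](O[Si](C)(C)C(C)(C)C)[C@@H](C)NC(C)=O)[C@@H]2C1 | intermediate
42 | seco ester, C20 allylic bromide, C21 thiol | CO[C@@H]1C[C@H](O[Si](CC)(CC)CC)[C@@H]2C=C[C@H](/C=C(\C)CBr)[C@](C)(/C=C/C(C)=C\C=C\C(=O)O[C@H]([C@H](C)CS)[C@H](C)[C@H](O[Si](C)(C)C(C)(C)C)[C@@H](C)NC(C)=O)[C@@H]2C1 | intermediate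
43 | 17-membered macrocyclic sulfide (S between C20 and C21) | CO[C@@H]1C[C@H](O[Si](CC)(CC)CC)[C@@H]2C=C[C@@H]3/C=C(C)/CSC[C@@H](C)[C@H]([C@H](C)[C@H](O[Si](C)(C)C(C)(C)C)[C@@H](C)NC(C)=O)OC(=O)/C=C/C=C(C)\C=C\[C@]3(C)[C@@H]2C1 | intermediate
44 | macrocyclic sulfoxide (configuration at sulfur not defined) | CO[C@@H]1C[C@H](O[Si](CC)(CC)CC)[C@@H]2C=C[C@@H]3/C=C(C)/CS(=O)C[C@@H](C)[C@H]([C@H](C)[C@H](O[Si](C)(C)C(C)(C)C)[C@@H](C)NC(C)=O)OC(=O)/C=C/C=C(C)\C=C\[C@]3(C)[C@@H]2C1 | intermediate
45 | 17-membered macrocyclic sulfone bridging C20 and C21 | CO[C@@H]1C[C@H](O[Si](CC)(CC)CC)[C@@H]2C=C[C@@H]3/C=C(C)/CS(=O)(=O)C[C@@H](C)[C@H]([C@H](C)[C@H](O[Si](C)(C)C(C)(C)C)[C@@H](C)NC(C)=O)OC(=O)/C=C/C=C(C)\C=C\[C@]3(C)[C@@H]2C1 | intermediate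
46 | C20 α-bromo sulfone (configuration at C20 not defined) | CO[C@@H]1C[C@H](O[Si](CC)(CC)CC)[C@@H]2C=C[C@@H]3/C=C(C)/C(Br)S(=O)(=O)C[C@@H](C)[C@H]([C@H](C)[C@H](O[Si](C)(C)C(C)(C)C)[C@@H](C)NC(C)=O)OC(=O)/C=C/C=C(C)\C=C\[C@]3(C)[C@@H]2C1 | intermediate
47 | thiirane 1,1-dioxide across C20–C21 (trans; ring carbons drawn without configuration) | CO[C@@H]1C[C@H](O[Si](CC)(CC)CC)[C@@H]2C=C[C@@H]3/C=C(C)/C4C([C@@H](C)[C@H]([C@H](C)[C@H](O[Si](C)(C)C(C)(C)C)[C@@H](C)NC(C)=O)OC(=O)/C=C/C=C(C)\C=C\[C@]3(C)[C@@H]2C1)S4(=O)=O | intermediate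
48 | bis-silylated descarbamoyl superstolide A (13-OTES, 25-OTBS) | CO[C@@H]1C[C@H](O[Si](CC)(CC)CC)[C@@H]2C=C[C@@H]3/C=C(C)/C=C/[C@@H](C)[C@H]([C@H](C)[C@H](O[Si](C)(C)C(C)(C)C)[C@@H](C)NC(C)=O)OC(=O)/C=C/C=C(C)\C=C\[C@]3(C)[C@@H]2C1 | intermediate
49 | descarbamoyl superstolide A 25-O-TBS ether (13-OH) | CO[C@@H]1C[C@H](O)[C@@H]2C=C[C@@H]3/C=C(C)/C=C/[C@@H](C)[C@H]([C@H](C)[C@H](O[Si](C)(C)C(C)(C)C)[C@@H](C)NC(C)=O)OC(=O)/C=C/C=C(C)\C=C\[C@]3(C)[C@@H]2C1 | intermediate
50 | 13-O-(N-trichloroacetyl)carbamate, 25-OTBS | CO[C@@H]1C[C@H](OC(=O)NC(=O)C(Cl)(Cl)Cl)[C@@H]2C=C[C@@H]3/C=C(C)/C=C/[C@@H](C)[C@H]([C@H](C)[C@H](O[Si](C)(C)C(C)(C)C)[C@@H](C)NC(C)=O)OC(=O)/C=C/C=C(C)\C=C\[C@]3(C)[C@@H]2C1 | intermediate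
51 | 25-O-tert-butyldimethylsilyl superstolide A | CO[C@@H]1C[C@H](OC(N)=O)[C@@H]2C=C[C@@H]3/C=C(C)/C=C/[C@@H](C)[C@H]([C@H](C)[C@H](O[Si](C)(C)C(C)(C)C)[C@@H](C)NC(C)=O)OC(=O)/C=C/C=C(C)\C=C\[C@]3(C)[C@@H]2C1 | intermediate
52 | superstolide A | CO[C@@H]1C[C@H](OC(N)=O)[C@@H]2C=C[C@@H]3/C=C(C)/C=C/[C@@H](C)[C@H]([C@H](C)[C@H](O)[C@@H](C)NC(C)=O)OC(=O)/C=C/C=C(C)\C=C\[C@]3(C)[C@@H]2C1 | target

**Step count**

Total: 37 steps. Longest linear sequence: 23 steps (from 1 through steps 1, 2, 5–15, 19 and 29–37).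

**Steps most likely to fail**

Step 34 (Ramberg–Bäcklund contraction). Over-halogenation at C20 or C21, hydroxide attack on the lactone, or base-induced migration of the trienoate double bonds may compete with clean extrusion under the one-flask conditions. The fallback sets out from sulfone 45 and separates halogenation from extrusion. The sulfone is deprotonated with LiN(SiMe3)2 (2.2 equiv, THF, −78 °C, the first equivalent being taken by the acetamide) and chlorinated with C2Cl6 to give the isolated C20 α-chloro sulfone F1. F1 is then treated with KOt-Bu in THF at −78 °C, a classical two-stage Ramberg–Bäcklund reaction with a strictly stoichiometric halogen and a hydroxide-free base, and the route is rejoined at 48.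

Step 32 (macrocyclic thioether formation). Oligomerisation at the thiolate stage, conjugate addition of the thiolate to the trienoate, or methanolysis of the allylic bromide before ring closure may lower the yield. The fallback sets out from allylic alcohol 40 and replaces the SN2 ring closure by a palladium-catalysed allylic substitution. Methyl chloroformate and pyridine give the C20 allylic methyl carbonate F2, and hydrazine acetate in DMF cleaves the thioacetate selectively to the thiol carbonate F3. Pd2(dba)3 with dppf at high dilution in THF then ionises the carbonate to the C18–C20 π-allyl complex of divalent palladium, which the thiol should attack at the less hindered C20 terminus, and the route is rejoined at sulfide 43.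

Step 29 (Yamaguchi esterification). Acylation of the hindered C23 hydroxyl by the mixed anhydride may be slow, so that DMAP-induced Z-to-E isomerisation at C4=C5 or S-to-O acetyl migration take over. The fallback sets out from alcohol 37 and boronate 18 and forms the ester bond with a small acid, the C2=C3 bond then serving as the point of fragment union. Alcohol 37 is acylated with diethylphosphonoacetic acid (DCC, DMAP cat.) to the phosphonoacetate F4. Boronate 18 is coupled with (Z)-3-iodobut-2-en-1-ol 21 (Pd(PPh3)4, TlOEt) to the dienol F5, which MnO2 oxidises to the (2Z,4E)-dienal F6. A Masamune–Roush Horner–Wadsworth–Emmons reaction of F4 with F6 (LiCl, i-Pr2NEt, CH3CN) should form C2=C3 as the E isomer, and the route is rejoined at seco ester 39.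

**Further compounds**

F1 | step 34 | C20 α-chloro sulfone of 45 (configuration at C20 not defined) | CO[C@@H]1C[C@H](O[Si](CC)(CC)CC)[C@@H]2C=C[C@@H]3/C=C(C)/C(Cl)S(=O)(=O)C[C@@H](C)[C@H]([C@H](C)[C@H](O[Si](C)(C)C(C)(C)C)[C@@H](C)NC(C)=O)OC(=O)/C=C/C=C(C)\C=C\[C@]3(C)[C@@H]2C1
F2 | step 32 | seco ester with C20 allylic methyl carbonate and C21 thioacetate | CO[C@@H]1C[C@H](O[Si](CC)(CC)CC)[C@@H]2C=C[C@H](/C=C(\C)COC(=O)OC)[C@](C)(/C=C/C(C)=C\C=C\C(=O)O[C@H]([C@H](C)CSC(C)=O)[C@H](C)[C@H](O[Si](C)(C)C(C)(C)C)[C@@H](C)NC(C)=O)[C@@H]2C1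
F3 | step 32 | seco ester with C20 allylic methyl carbonate and C21 thiol | CO[C@@H]1C[C@H](O[Si](CC)(CC)CC)[C@@H]2C=C[C@H](/C=C(\C)COC(=O)OC)[C@](C)(/C=C/C(C)=C\C=C\C(=O)O[C@H]([C@H](C)CS)[C@H](C)[C@H](O[Si](C)(C)C(C)(C)C)[C@@H](C)NC(C)=O)[C@@H]2C1
F4 | step 29 | diethylphosphonoacetate of alcohol 37 | CCOP(=O)(OCC)CC(=O)O[C@H]([C@H](C)CSC(C)=O)[C@H](C)[C@H](O[Si](C)(C)C(C)(C)C)[C@@H](C)NC(C)=O
F5 | step 29 | decalin (2Z,4E)-dienol (C3 alcohol) | CO[C@@H]1C[C@H](O[Si](CC)(CC)CC)[C@@H]2C=C[C@H](/C=C(\C)CO[Si](CC)(CC)CC)[C@](C)(/C=C/C(C)=C\CO)[C@@H]2C1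
F6 | step 29 | decalin (2Z,4E)-dienal (C3 aldehyde) | CO[C@@H]1C[C@H](O[Si](CC)(CC)CC)[C@@H]2C=C[C@H](/C=C(\C)CO[Si](CC)(CC)CC)[C@](C)(/C=C/C(C)=C\C=O)[C@@H]2C1
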